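At 6.00 h, intermediate B reads 24.8 % of the charge in Friday's flask and 25.2 % in Thursday's, though Friday's flask was charged with 1.48 times the substrate.

| setting | Friday's | Thursday's | flask |
|---|---|---|---|
| substrate | 0.40 M | 0.27 M | 0.40 M |
| remark | the very flask that is asked about, followed so far | run made earlier |  |
| time |  |  | 40 h |

| run | time / h | intermediate B / % | target / % |
|---|---|---|---|
| Friday's | 3.00 | 14.2 | 0 |
| Friday's | 4.00 | 20.5 | 0 |
| Friday's | 5.00 | 23.5 | 0 |
| Friday's | 6.00 | 24.8 | 0.7 |
| Friday's | 10.0 | 30.6 | 2.9 |
| Friday's | 12.0 | 32.3 | 4.9 |
| Thursday's | 3.00 | 14.7 | 0.2 |
| Thursday's | 4.00 | 18.2 | 0.1 |
| Thursday's | 6.00 | 25.2 | 0.2 |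
| Thursday's | 8.00 | 30.2 | 2.2 |
| Thursday's | 12.0 | 30.8 | 3.7 |
| Thursday's | 15.0 | 29.1 | 7.8 |

(standard deviation of a reading: 1 percentage point)

1. time up to 40 h at which intermediate B stands highest
2. the amount of intermediate B, in percent of the substrate charged, at that time
3. earliest time at which at least nineteen twentieths of that best amount are there
4. latest time at which they still are

- in percentages every species weighs as the substrate in it: one idle adduct counts as two
- for target the idle adduct is counted in
- the analysis behind the earlier runs scatters by 1 percentage point, standard deviation
- reactions considered so far: intermediate C -> target; substrate + target <-> idle adduct; intermediate B -> intermediate C; substrate -> intermediate A; intermediate A -> intermediate B; substrate -> decomposition product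
- in an amount of target, one idle adduct counts as one target

1. Main steps alone: substrate to intermediate A to intermediate B. For a rate of order n in substrate, the fraction made by a given early time, with the rate constant held fixed, scales as the charge to the power n minus one. That pair of readings gives an apparent order of 0.959, which is first order within a scatter of 1 percentage point. In fractions of the charge, then, both runs are read as one curve.

2. Add the drain, intermediate B to intermediate C. The rise now turns over, and at the top B is made as fast as it is used. The pooled readings flatten between 10.0 h and 12.0 h, so the top is read at 11.0 h, and the three readings there average 31.2 %. If feed and drain share one constant k, B goes as kt times exp(-kt) and peaks at the reciprocal of k; this form is used here for the time of the top, not for its height. This gives the first-order clock, the time of B's top taken as the reciprocal of the rate constant, with substrate falling as exp(-t/clock). Thursday's reading at 8.00 h is 0.967 of the top and the one at 15.0 h is 0.932, so the reckoned window opens near the first time and shuts just before the second.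

3. Add the rest. Target, adduct counted in, reads 4.9 % at 12.0 h in Friday's flask, less than the 36.8 % of substrate the clock leaves at the top. An idle adduct holds one substrate for each target, so this reckoning keeps the top where step 2 put it. Decomposition product is not read.

The forecast put the top later than this reckoning, with 32.8 % at 13.5 h and a window from 10 h to 20 h, since “The richer flask ties up more substrate as adduct”.

The simulation gives 31.2 % at 11.1 h, with the window from 8.25 h to 14.7 h.

    intermediate C → target (k = 6.60 × 10⁻⁴ min⁻¹)
    substrate + target ⇌ idle adduct, settled at all times (K = 3.30 M⁻¹)
    intermediate B → intermediate C (k = 0.00188 min⁻¹)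
    substrate → intermediate A (k = 0.00140 min⁻¹)
    intermediate A → intermediate B (k = 0.0175 min⁻¹)
    substrate → decomposition product (k = 5.29 × 10⁻⁷ min⁻¹)

In this flask at 7.59 h, the half-life of substrate by its conversion into intermediate A is 8.3 h, longer than the 6.1 h of intermediate B by its conversion into intermediate C, and the clock's half-life of 7.62 h lies between them. The clock leaves 36.5 % substrate at the top, where this flask holds 38.3 %; at 25 h it leaves 10.3 %, and the neighbour flask read then holds 11.1 %.

The numbers in the tables are calculated on assumed constants; noise was put on by code.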